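**Remark on the chemistry (assumption):** 17 is treated as the 2-hydroxy-1,4-benzoquinone tautomer drawn in the SMILES; it is achiral. Formaldehyde (10) is used as its polymer, paraformaldehyde.

**Numbering used throughout:** 1 2,6-dimethoxytoluene; 2 dibromide of 1; 3 resorcinol diol; 4 bis-MOM arene; 5 ethylene oxide; 6 aryllithium; 7 arylethanol; 8 arylethyl bromide; 9 2-bromothiophene; 10 formaldehyde; 11 chloromethylthiophene; 12 bis(5-bromothiophen-2-yl)methane; 13 Grignard reagent; 14 coupled bis-thiophene; 15 saturated bis-arene; 16 tetraphenol; 17 target.

## Analysis of the target

Target 17 has two identical, fully substituted 1,4-benzoquinone rings, each 2-hydroxy-5-methoxy-6-methyl, joined through their C3 atoms by an unbranched chain of thirteen methylene groups (c1 to c13). There is no stereocentre and no double-bond geometry to set; the molecule has a mirror plane through c7. The sensitive part is the hydroxyquinone, a redox-active vinylogous acid next to a vinylogous methyl ester. It would not survive bases, nucleophiles or organometallic reagents, so both quinones have to appear at the very end. Two things make the synthesis hard. The first is the placement of four different oxygen functions on each ring, with the hydroxyl next to the chain and the methoxy next to the methyl. The second is the odd chain length, which rules out joining two identical halves at a central bond and calls for a one-carbon centre piece. The first problem is eased by a local symmetry: if, at the arene oxidation level, the two oxygens flanking the chain carry one kind of protecting group and the two flanking the methyl are methyl ethers, the ring has a mirror axis through the chain carbon and the methyl carbon, and oxidation of either para oxygen pair gives the same quinone. The strategy rests on the second feature: the nine carbons c3 to c11 match bis(thiophen-2-yl)methane atom for atom. Carbons c3–c6 and c8–c11 are the carbons of two thiophene rings and c7 is the methane carbon, so the inert chain can travel as two aromatic rings that accept cross-coupling at c3 and c11 and later lose sulfur.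

## Retrosynthetic reasoning

**17 ⇒ 16.** Only C–O bonds change: each quinone is traced back to a phenol with a para methoxy group in tetraphenol 16. The quinone cannot be carried through carbanion chemistry, and oxidative demethylation needs exactly this para relationship. Because of the ring's mirror axis, both phenol/methoxy pairs give the same quinone, so the forward oxidation only has to stop at the two-electron stage per ring.

**16 ⇒ 15.** The four phenols are masked as methoxymethyl (MOM) ethers in 15. This keeps them distinct from the two methyl ethers, makes the rings inert to bases, organometallics and nickel, and the acetals later direct lithiation to the carbon between them. Mild acid must remove them without touching the methyl ethers.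

**15 ⇒ 14.** No carbon–carbon bond is cut. Instead c3/c6 and c8/c11 are joined through sulfur, turning the central nonane stretch into the two thiophene rings of 14. This converts an unfunctionalised alkane into heteroarenes with reactive α-positions at c3 and c11 and supplies the odd central carbon c7. The forward step has to excise both sulfur atoms and saturate all eight ring carbons.

**14 ⇒ 13 + 12.** The bonds c2–c3 and c11–c12 are cut, between each ethylene spacer and a thiophene α-carbon. Here an sp2 electrophile (the dibromide 12) meets a primary alkyl nucleophile (Grignard reagent 13, two equivalents), so the partners are differentiated and no statistical mixture arises. Cutting at the ring–c1 bond would mean coupling at an arene carbon flanked by two alkoxy groups. Cutting c1–c2 would need an sp3–sp3 union. The forward reaction must couple both C–Br bonds without β-hydride elimination and without deprotonating c7.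

**13 ⇒ 8 ⇒ 7.** Functional-group changes only: the C–Mg bond comes from the C–Br bond of 8, and that from the primary alcohol 7.

**7 ⇒ 4 + 5.** The ring–c1 bond is cut to an aryl anion from 4 and ethylene oxide (5), which supplies c1, c2 and the hydroxyl. The anion site is the only ring hydrogen of 4 and lies between two MOM ethers, so lithiation there needs no selectivity argument beyond chelation.

**4 ⇒ 3 ⇒ 2 ⇒ 1.** The two MOM-bearing oxygens are traced back through diol 3 to the C–Br bonds of 2 and then to C–H bonds of 1. These are the two positions of 1 that are ortho to one methoxy and para to the other. The methyl ethers of 1 therefore end up beside the methyl, and the new oxygens beside the future chain.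

**12 ⇒ 9 + 10.** Both bonds from c7 to the thiophenes are cut: formaldehyde (10) is c7 and links two molecules of 2-bromothiophene (9). The bromine first blocks one α-position during the condensation and then serves as the coupling handle.

## Alternatives that were turned down

**Alternative 1:** Each benzenoid ring is opened at the bond between the chain-bearing ring carbon and its ester-bearing neighbour. This leads back to the open-chain diester A2, dimethyl 4,24-dimethyl-3,5,7,21,23,25-hexaoxoheptacosanedioate. In the forward direction mild aqueous base lets the C2 methylene of each triketo ester unit add to its C7 ketone, and dehydration and enolisation give the bis(resorcylate) A1, dimethyl 6,6'-(tridecane-1,13-diyl)bis(2,4-dihydroxy-3-methylbenzoate).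
- For it: both rings arise from acyclic material in one operation, the positions of chain and methyl are fixed by the carbon sequence, and no organometallic coupling is needed.
- Against it: A1 has only two ring oxygens and carries an ester carbon where 17 needs oxygen. Reaching 17 would need decarboxylation, oxygenation of both carbons flanking the chain, and methylation of just one of the two hydroxyls flanking the methyl. That is at least five further operations, with regiochemical choices that A1 does not predispose. A2 itself, with six ketones and two esters on a long chain, is laborious to assemble and prone to other cyclisations, such as pyranone formation and Claisen-type closure.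
- Comparison: the ring construction is more elegant, but the chosen route starts with the full oxygen pattern already on a cheap arene and needs three steps after its key step.

**Alternative 2:** Each ring is disconnected at the bond between the hydroxyl-bearing carbon next to the chain and the methoxy-bearing carbon. This leads to the bis(cyclobutenone) A4, 2,2'-(tridecane-1,13-diyl)bis[4-hydroxy-3-isopropoxy-4-(1-methoxyprop-1-en-2-yl)cyclobut-2-en-1-one]. Heating A4 opens both four-membered rings to dienylketenes, which close by 6π electrocyclisation and tautomerise (Moore-type rearrangement). The product is A3, 6,6'-(tridecane-1,13-diyl)bis(5-isopropoxy-2-methoxy-3-methylbenzene-1,4-diol).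
- For it: both hexasubstituted rings are delivered at the hydroquinone level with every substituent placed by the order of additions to a squarate. The two ether oxygens are already differentiated, isopropyl beside the chain and methyl beside the ring methyl. Only oxidation and selective de-isopropylation remain. On regiocontrol by construction this is as strong as the chosen route or stronger, and it avoids a catalytic hydroxylation.
- Against it: A4 requires an odd C13 α,ω-dimetal reagent, itself several steps from a diacid, added twice to a squarate ester. A thermally and configurationally delicate β-methoxyalkenyl lithium reagent must then add twice, regioselectively, to strained and highly electrophilic diones. Every operation is twofold on an acid-labile bifunctional intermediate.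
- Comparison: the step count is similar, about ten. The chosen route offers robust ether intermediates throughout and a tether built from two bulk chemicals, and it concentrates the risk in one well-understood cross-coupling.

**Alternative 3:** The tether is cut at c3–c4 and c10–c11, two sp3–sp3 bonds. The pieces are the bis(N-hydroxyphthalimide) ester A6, bis(1,3-dioxoisoindolin-2-yl) nonanedioate, and two molecules of the redox-active ester A7, 1,3-dioxoisoindolin-2-yl 4-[2,6-bis(methoxymethoxy)-3,5-dimethoxy-4-methylphenyl]butanoate. Forward, cathodic reduction with a nickel catalyst bearing a tridentate nitrogen ligand, against a sacrificial anode, fragments all four esters to primary alkyl radicals with fourfold decarboxylation and couples them. The product A5, 1,13-bis[2,6-bis(methoxymethoxy)-3,5-dimethoxy-4-methylphenyl]tridecane, is the same compound as 15.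
- For it: it lands directly on the saturated tether, one step fewer after the key step, from a cheap odd diacid, and the acetals tolerate the conditions. On step economy after the key step it is stronger.
- Against it: the two partners are unactivated primary alkyl radicals of the same kind, which the catalyst cannot tell apart. Homodimer of A7, chain-extended oligomers of A6 and reduced fragments must form alongside the 2:1 product, and these differ only in the number of methylene groups. A7 also needs a four-carbon acid chain on the hindered arene plus an activation step.
- Comparison: in the chosen route the nucleophile (sp3 C–Mg) and the electrophile (sp2 C–Br) are distinct, so cross-selectivity is built in. The price is one extra step for sulfur removal.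

Key step: step 7

## Route

Step 1
Reactants: 1 2,6-dimethoxytoluene
Product: 2 1,5-dibromo-2,4-dimethoxy-3-methylbenzene
Conditions: NBS (2.1 equiv), MeCN, 0 °C to rt, dark
Reagents that add atoms: N-bromosuccinimide, O=C1CCC(=O)N1Br
Why: Electrophilic aromatic bromination; C3 and C5 of 1 are each ortho to one methoxy group and para to the other while C4 is meta to both, so two equivalents of NBS in a polar solvent should stop at the 3,5-dibromide, and the absence of light and initiator protects the benzylic methyl.

Step 2
Reactants: 2 1,5-dibromo-2,4-dimethoxy-3-methylbenzene
Product: 3 4,6-dimethoxy-5-methylbenzene-1,3-diol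
Conditions: Pd2(dba)3 (2 mol %), 2-(di-tert-butylphosphino)-2',4',6'-triisopropylbiphenyl (8 mol %), KOH (6 equiv), 1,4-dioxane/H2O, 100 °C, argon; then aq. HCl
Reagents that add atoms: potassium hydroxide, [K+].[OH-]
Why: Palladium-catalysed hydroxylation of aryl bromides (C–O cross-coupling of the Buchwald–Hartwig family); the bulky electron-rich biarylphosphine permits oxidative addition to the ortho-methoxy bromide and C–O reductive elimination, and the phenoxide formed first is meta to the second bromide and so does not deactivate it by resonance. The diol is air-sensitive and should be carried on at once.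

Step 3
Reactants: 3 4,6-dimethoxy-5-methylbenzene-1,3-diol
Product: 4 1,5-bis(methoxymethoxy)-2,4-dimethoxy-3-methylbenzene
Conditions: MOMCl (3 equiv), i-Pr2NEt (4 equiv), CH2Cl2, 0 °C to rt
Reagents that add atoms: chloromethyl methyl ether, COCCl
Why: O-Alkylation of both phenols by the α-chloro ether through its oxocarbenium ion with a hindered amine base; the bis-acetal is stable to bases and organometallics and is the directing group for the next step.

Step 4
Reactants: 4 1,5-bis(methoxymethoxy)-2,4-dimethoxy-3-methylbenzene; 5 ethylene oxide
Product: 7 2-[2,6-bis(methoxymethoxy)-3,5-dimethoxy-4-methylphenyl]ethan-1-ol, via aryllithium 6 (not isolated)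
Conditions: n-BuLi (1.1 equiv), THF, 0 °C; then 5 (3 equiv, THF solution), −78 °C to rt; aq. NH4Cl
Reagents that add atoms: none
Why: Directed ortho-metalation; the single ring hydrogen of 4 lies between two MOM ethers that both coordinate lithium, so n-BuLi removes it in preference to the far less acidic methyl hydrogens, and 6 opens the epoxide by SN2 attack at CH2 to give the 2-arylethanol on protonation.

Step 5
Reactants: 7 2-[2,6-bis(methoxymethoxy)-3,5-dimethoxy-4-methylphenyl]ethan-1-ol
Product: 8 2-(2-bromoethyl)-1,3-bis(methoxymethoxy)-4,6-dimethoxy-5-methylbenzene
Conditions: CBr4 (1.3 equiv), PPh3 (1.4 equiv), 2,6-lutidine (0.2 equiv), CH2Cl2, 0 °C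
Reagents that add atoms: carbon tetrabromide, BrC(Br)(Br)Br
Why: Appel reaction; bromide displaces the alkoxyphosphonium group at the primary carbon by SN2 under nearly neutral conditions that the MOM acetals tolerate, with lutidine buffering traces of HBr.

Step 6
Reactants: 9 2-bromothiophene; 10 formaldehyde (as paraformaldehyde)
Product: 12 bis(5-bromothiophen-2-yl)methane, via 2-bromo-5-(chloromethyl)thiophene 11 (not isolated)
Conditions: (CH2O)n (1 equiv), 9 (3 equiv), ZnCl2 (0.3 equiv), conc. aq. HCl, AcOH, 50 °C
Reagents that add atoms: none
Why: Blanc chloromethylation followed by Friedel–Crafts alkylation; the only free α-position of 9 attacks protonated formaldehyde, and the thenyl chloride 11 ionises with ZnCl2 and alkylates a second molecule of 9 at C5. Bromine blocks the other α-position and the β-positions are much less nucleophilic, so with excess 9 the condensation should stop at the diarylmethane.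

Step 7
Reactants: 8 2-(2-bromoethyl)-1,3-bis(methoxymethoxy)-4,6-dimethoxy-5-methylbenzene; 12 bis(5-bromothiophen-2-yl)methane
Product: 14 bis(5-{2-[2,6-bis(methoxymethoxy)-3,5-dimethoxy-4-methylphenyl]ethyl}thiophen-2-yl)methane, via arylethylmagnesium bromide 13 (not isolated)
Conditions: 8 (2.5 equiv), Mg turnings (activated with a crystal of iodine), THF, 35 °C; then 12 (1 equiv), NiCl2(Ph2PCH2CH2CH2PPh2) (5 mol %), THF, 0 °C to 45 °C
Reagents that add atoms: none
Why: Magnesium inserts into the primary C–Br bond of 8 to give 13; slow addition limits Wurtz dimerisation, and the ortho MOM oxygens may chelate magnesium without opening an elimination path because the β-carbon carries no leaving group. The divalent nickel precatalyst is reduced by 13 to a zerovalent nickel–diphosphine species that adds oxidatively into a thienyl C–Br bond of 12; transmetalation from 13 and reductive elimination form the C(sp2)–C(sp3) bond c2–c3, and the same cycle at the second bromide forms c11–c12. The closest known reaction type is the Kumada–Tamao–Corriu coupling of 2-bromothiophenes with primary alkylmagnesium halides under nickel–diphosphine catalysis. No ring is closed and no stereocentre is created. Reductive elimination has to outrun β-hydride elimination from the alkylnickel intermediate, whose β-hydrogens are benzylic; the cis-chelating diphosphine holds thienyl and alkyl adjacent and leaves no vacant site, which favours coupling. The methylene between the two thiophenes is the only acidic C–H, and an alkylmagnesium bromide in THF at or below 45 °C is a kinetically slow base towards carbon acids of that strength; bromine–magnesium exchange at the thiophene is likewise slow for a primary alkyl Grignard reagent. The arene of 13 is hexasubstituted with only ether and alkyl groups and offers no competing C–H, C–halogen or electrophilic site, and insertion of nickel into thiophene C–S bonds is much slower than into C–Br at this temperature.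

Step 8
Reactants: 14 bis(5-{2-[2,6-bis(methoxymethoxy)-3,5-dimethoxy-4-methylphenyl]ethyl}thiophen-2-yl)methane
Product: 15 1,13-bis[2,6-bis(methoxymethoxy)-3,5-dimethoxy-4-methylphenyl]tridecane
Conditions: Raney Ni (W-2, large excess), H2 (1 atm), EtOH/THF, reflux
Reagents that add atoms: none
Why: Raney nickel reductive desulfurisation; hydrogenolysis of the four C–S bonds and saturation of the former ring carbons turns each 2,5-dialkylthiophene into four methylene groups, so c3–c11 become a saturated chain. Aryl methyl ethers, MOM acetals and the hexasubstituted benzene rings are inert here, and the hydrogen atmosphere should prevent alkenes from surviving.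

Step 9
Reactants: 15 1,13-bis[2,6-bis(methoxymethoxy)-3,5-dimethoxy-4-methylphenyl]tridecane
Product: 16 2,2'-(tridecane-1,13-diyl)bis(4,6-dimethoxy-5-methylbenzene-1,3-diol)
Conditions: HCl (conc., cat.), degassed MeOH/THF, 50 °C, argon
Reagents that add atoms: none
Why: Acid-catalysed acetal exchange; each protonated MOM group transfers its methoxymethyl cation to methanol and frees a phenol, while the aryl methyl ethers are stable to dilute acid. Oxygen is excluded because the tetraphenol is very electron-rich, and the crude product should go straight into the oxidation.

Step 10
Reactants: 16 2,2'-(tridecane-1,13-diyl)bis(4,6-dimethoxy-5-methylbenzene-1,3-diol)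
Product: 17 3,3'-(tridecane-1,13-diyl)bis(2-hydroxy-5-methoxy-6-methylcyclohexa-2,5-diene-1,4-dione)
Conditions: (NH4)2Ce(NO3)6 (4.4 equiv), MeCN/H2O, 0 °C, short reaction time
Reagents that add atoms: water, O
Why: Oxidative demethylation of a para-methoxyphenol; two one-electron oxidations by tetravalent cerium, addition of water at the methoxy-bearing para carbon and loss of methanol from the hemiketal give the para-quinone. The two phenol/para-methoxy pairs of each ring are mirror images across the axis through the chain carbon and the methyl carbon, so either path gives the same ring, with the second phenol left as the quinone hydroxyl beside the chain and the remaining methoxy beside the methyl.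

## Compound list

1 | 2,6-dimethoxytoluene (1,3-dimethoxy-2-methylbenzene) | Cc1c(OC)cccc1OC | starting material
2 | 1,5-dibromo-2,4-dimethoxy-3-methylbenzene | COc1c(Br)cc(Br)c(OC)c1C | intermediate
3 | 4,6-dimethoxy-5-methylbenzene-1,3-diol | COc1c(O)cc(O)c(OC)c1C | intermediate
4 | 1,5-bis(methoxymethoxy)-2,4-dimethoxy-3-methylbenzene | COCOc1cc(OCOC)c(OC)c(C)c1OC | intermediate
5 | ethylene oxide (oxirane) | C1CO1 | starting material
6 | [2,6-bis(methoxymethoxy)-3,5-dimethoxy-4-methylphenyl]lithium | [Li]c1c(OCOC)c(OC)c(C)c(OC)c1OCOC | intermediate
7 | 2-[2,6-bis(methoxymethoxy)-3,5-dimethoxy-4-methylphenyl]ethan-1-ol | COCOc1c(CCO)c(OCOC)c(OC)c(C)c1OC | intermediate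
8 | 2-(2-bromoethyl)-1,3-bis(methoxymethoxy)-4,6-dimethoxy-5-methylbenzene | COCOc1c(CCBr)c(OCOC)c(OC)c(C)c1OC | intermediate
9 | 2-bromothiophene | Brc1cccs1 | starting material
10 | formaldehyde (used as paraformaldehyde) | C=O | starting material
11 | 2-bromo-5-(chloromethyl)thiophene | ClCc1ccc(Br)s1 | intermediate
12 | bis(5-bromothiophen-2-yl)methane | Brc1ccc(Cc2ccc(Br)s2)s1 | intermediate
13 | {2-[2,6-bis(methoxymethoxy)-3,5-dimethoxy-4-methylphenyl]ethyl}magnesium bromide | COCOc1c(CC[Mg]Br)c(OCOC)c(OC)c(C)c1OC | intermediate
14 | bis(5-{2-[2,6-bis(methoxymethoxy)-3,5-dimethoxy-4-methylphenyl]ethyl}thiophen-2-yl)methane | COCOc1c(CCc2ccc(Cc3ccc(CCc4c(OCOC)c(OC)c(C)c(OC)c4OCOC)s3)s2)c(OCOC)c(OC)c(C)c1OC | intermediate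
15 | 1,13-bis[2,6-bis(methoxymethoxy)-3,5-dimethoxy-4-methylphenyl]tridecane | COCOc1c(CCCCCCCCCCCCCc2c(OCOC)c(OC)c(C)c(OC)c2OCOC)c(OCOC)c(OC)c(C)c1OC | intermediate
16 | 2,2'-(tridecane-1,13-diyl)bis(4,6-dimethoxy-5-methylbenzene-1,3-diol) | COc1c(C)c(OC)c(O)c(CCCCCCCCCCCCCc2c(O)c(OC)c(C)c(OC)c2O)c1O | intermediate
17 | 3,3'-(tridecane-1,13-diyl)bis(2-hydroxy-5-methoxy-6-methylcyclohexa-2,5-diene-1,4-dione) | COC1=C(C)C(=O)C(O)=C(CCCCCCCCCCCCCC2=C(O)C(=O)C(C)=C(OC)C2=O)C1=O | target

## Step count and risk

Total step count: 10. Longest linear sequence: 9 steps (steps 1–5 and 7–10, from 1); step 6 is the one-step side branch.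

Steps least certain to work:

**Step 7 (key step).** The most likely failures are stalling after the first of the two couplings and β-hydride elimination from the alkylnickel intermediate, which reduces the thienyl bromide and consumes the Grignard reagent. Deprotonation of the doubly activated methylene by excess Grignard reagent, and Wurtz-type dimerisation during magnesium insertion, are also possible. Fallback, from 8: E2 elimination with KOtBu in THF should give 1-ethenyl-2,6-bis(methoxymethoxy)-3,5-dimethoxy-4-methylbenzene F1. Hydroboration with 9-borabicyclo[3.3.1]nonane in THF should give 9-{2-[2,6-bis(methoxymethoxy)-3,5-dimethoxy-4-methylphenyl]ethyl}-9-borabicyclo[3.3.1]nonane F2. F2 is coupled in the same flask with 12 under PdCl2(dppf) (dppf = (Ph2PC5H4)2Fe) and aqueous K3PO4 at 60 °C, a B-alkyl Suzuki–Miyaura coupling, and rejoins the route at 14. The boron nucleophile is non-basic, which removes both the deprotonation and the halogen–metal exchange problem while forming the same two bonds.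

**Step 2.** The second hydroxylation may be incomplete. The phenoxide may also arylate a remaining C–Br bond to give a diaryl ether, hydrodebromination may compete, and the electron-rich diol may oxidise in air during work-up. Fallback, from 2: Miyaura borylation (bis(pinacolato)diboron, PdCl2(dppf), KOAc, dioxane, 90 °C) should give 2,2'-(4,6-dimethoxy-5-methyl-1,3-phenylene)bis(4,4,5,5-tetramethyl-1,3,2-dioxaborolane) F3. Oxidation with H2O2/NaOH in THF at 0 °C returns to the route at 3.

**Step 4.** The chelated, doubly ortho-substituted aryllithium may open the epoxide only slowly, so that protonation by adventitious acid or decomposition on warming returns 4. Fallback, from 4 through the same aryllithium 6: quenching with allyl bromide should give 2,6-bis(methoxymethoxy)-3,5-dimethoxy-4-methyl-1-(prop-2-en-1-yl)benzene F4. Lemieux–Johnson cleavage (OsO4 cat., NaIO4, 2,6-lutidine, dioxane/H2O) should give 2-[2,6-bis(methoxymethoxy)-3,5-dimethoxy-4-methylphenyl]acetaldehyde F5, which is reduced in the same flask with NaBH4 to rejoin the route at 7.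

**Step 6.** Further alkylation through the β-positions may give oligomers. Acid-mediated migration or loss of bromine, and stalling at the chloromethyl stage, are the other concerns. Fallback, from 9: deprotonation at C5 with LiN(iPr)2 in THF at −78 °C should give (5-bromothiophen-2-yl)lithium F6. Half an equivalent of ethyl formate converts F6 into bis(5-bromothiophen-2-yl)methanol F7. Ionic hydrogenation of the doubly thienylic carbinol with Et3SiH/CF3CO2H in CH2Cl2 at 0 °C rejoins the route at 12.

**Step 10.** The hydroxyquinone may be over-oxidised or degraded by excess oxidant, phenoxy radicals may couple intermolecularly, and 16 may oxidise uncontrollably in air before the step. Fallback, from 15: the order of the last two steps is reversed. Oxidation of the tetra-ether with (NH4)2Ce(NO3)6 in MeCN/H2O should give 3,3'-(tridecane-1,13-diyl)bis[5-methoxy-2-(methoxymethoxy)-6-methylcyclohexa-2,5-diene-1,4-dione] F8, since both methoxy/MOM-oxy para pairs of a ring again give the same quinone. The vinylogous MOM ester is then removed with dilute HCl in MeOH at room temperature to arrive at 17 without ever handling the free tetraphenol.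

## Further compounds

F1 | step 7 | 1-ethenyl-2,6-bis(methoxymethoxy)-3,5-dimethoxy-4-methylbenzene | COCOc1c(C=C)c(OCOC)c(OC)c(C)c1OC
F2 | step 7 | 9-{2-[2,6-bis(methoxymethoxy)-3,5-dimethoxy-4-methylphenyl]ethyl}-9-borabicyclo[3.3.1]nonane | COCOc1c(CCB2C3CCCC2CCC3)c(OCOC)c(OC)c(C)c1OC
F3 | step 2 | 2,2'-(4,6-dimethoxy-5-methyl-1,3-phenylene)bis(4,4,5,5-tetramethyl-1,3,2-dioxaborolane) | COc1c(B2OC(C)(C)C(C)(C)O2)cc(B2OC(C)(C)C(C)(C)O2)c(OC)c1C
F4 | step 4 | 2,6-bis(methoxymethoxy)-3,5-dimethoxy-4-methyl-1-(prop-2-en-1-yl)benzene | COCOc1c(CC=C)c(OCOC)c(OC)c(C)c1OC
F5 | step 4 | 2-[2,6-bis(methoxymethoxy)-3,5-dimethoxy-4-methylphenyl]acetaldehyde | COCOc1c(CC=O)c(OCOC)c(OC)c(C)c1OC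
F6 | step 6 | (5-bromothiophen-2-yl)lithium | [Li]c1ccc(Br)s1
F7 | step 6 | bis(5-bromothiophen-2-yl)methanol | OC(c1ccc(Br)s1)c1ccc(Br)s1
F8 | step 10 | 3,3'-(tridecane-1,13-diyl)bis[5-methoxy-2-(methoxymethoxy)-6-methylcyclohexa-2,5-diene-1,4-dione] | COCOC1=C(CCCCCCCCCCCCCC2=C(OCOC)C(=O)C(C)=C(OC)C2=O)C(=O)C(OC)=C(C)C1=O
A1 | alternative 1 | dimethyl 6,6'-(tridecane-1,13-diyl)bis(2,4-dihydroxy-3-methylbenzoate) | COC(=O)c1c(O)c(C)c(O)cc1CCCCCCCCCCCCCc1cc(O)c(C)c(O)c1C(=O)OC
A2 | alternative 1 | dimethyl 4,24-dimethyl-3,5,7,21,23,25-hexaoxoheptacosanedioate (mixture of stereoisomers; both centres are lost on aromatisation) | COC(=O)CC(=O)C(C)C(=O)CC(=O)CCCCCCCCCCCCCC(=O)CC(=O)C(C)C(=O)CC(=O)OC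
A3 | alternative 2 | 6,6'-(tridecane-1,13-diyl)bis(5-isopropoxy-2-methoxy-3-methylbenzene-1,4-diol) | COc1c(C)c(O)c(OC(C)C)c(CCCCCCCCCCCCCc2c(OC(C)C)c(O)c(C)c(OC)c2O)c1O
A4 | alternative 2 | 2,2'-(tridecane-1,13-diyl)bis[4-hydroxy-3-isopropoxy-4-(1-methoxyprop-1-en-2-yl)cyclobut-2-en-1-one] (mixture of stereoisomers; carbinol centres and alkene geometry are lost on rearrangement) | COC=C(C)C1(O)C(OC(C)C)=C(CCCCCCCCCCCCCC2=C(OC(C)C)C(O)(C(C)=COC)C2=O)C1=O
A5 | alternative 3 | 1,13-bis[2,6-bis(methoxymethoxy)-3,5-dimethoxy-4-methylphenyl]tridecane | COCOc1c(CCCCCCCCCCCCCc2c(OCOC)c(OC)c(C)c(OC)c2OCOC)c(OCOC)c(OC)c(C)c1OC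
A6 | alternative 3 | bis(1,3-dioxoisoindolin-2-yl) nonanedioate | O=C(CCCCCCCC(=O)ON1C(=O)c2ccccc2C1=O)ON1C(=O)c2ccccc2C1=O
A7 | alternative 3 | 1,3-dioxoisoindolin-2-yl 4-[2,6-bis(methoxymethoxy)-3,5-dimethoxy-4-methylphenyl]butanoate | COCOc1c(CCCC(=O)ON2C(=O)c3ccccc3C2=O)c(OCOC)c(OC)c(C)c1OC
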